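The numbers in the tables stem from a simulated flask from invented constants; scatter was added.

Late in the west run the starting material reads 0% at 5.00 d, and still the product climbs from 60.4% to 84.4% by 8.00 d, so something unseen, an intermediate, stands between the two.

| setting | north-east | west | north-west | alpha | beta | gamma | theta | zeta |
|---|---|---|---|---|---|---|---|---|
| starting material | 10 mM (fed, over 4.0 d) | 10 mM (fed, over 4.0 d) | 10 mM (fed, over 4.0 d) | 10 mM (fed, over 4.0 d) | 10 mM (fed, over 6.0 d) | 10 mM (fed, over 10 d) | 10 mM (fed, over 15 d) | 10 mM (fed, over 20 d) |
| protic impurity | 1 mM | 1 mM | 1.5 mM | 1.00 mM | 1.00 mM | 1.00 mM | 1.00 mM | 1.00 mM |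
| catalyst | 0.075 mol% | 0.3 mol% | 0.15 mol% | 0.15 mol% | 0.15 mol% | 0.15 mol% | 0.15 mol% | 0.15 mol% |
| remark | run made earlier | run made earlier | run made earlier |  |  |  |  |  |
| time |  |  |  | 6.0 d | 6.0 d | 6.0 d | 6.0 d | 6.0 d |

| run | time / d | product / % | starting material / % |
|---|---|---|---|
| north-east | 0.417 | 0.9 | 4.6 |
| north-east | 1.04 | 0.6 | 5.7 |
| north-east | 2.08 | 3.7 | 5.4 |
| north-east | 3.00 | 8.5 | 6.1 |
| north-east | 4.00 | 14.1 | 5.7 |
| north-east | 6.00 | 28.4 | 0 |
| north-east | 8.00 | 40.6 | 0 |
| west | 0.625 | 0.9 | 4.5 |
| west | 0.833 | 1.9 | 5.1 |
| west | 1.25 | 4.3 | 5.6 |
| west | 2.08 | 13.3 | 5.6 |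
| west | 3.00 | 25.6 | 5.3 |
| west | 5.00 | 60.4 | 0 |
| west | 8.00 | 84.4 | 0.6 |
| north-west | 0.625 | 0.5 | 4.7 |
| north-west | 1.04 | 1.5 | 5.3 |
| north-west | 2.08 | 7.4 | 5.9 |
| north-west | 4.00 | 26.0 | 5.4 |
| north-west | 8.00 | 62.6 | 0.3 |

(standard deviation of a reading: 0.3 percentage points)

- percentages count the whole charge, also what has not yet gone in
- "hardly changes" means that all values lie within two and a half points (for a concentration: within two and a half percent of the largest)

- amount of product at the end, in percent of the starting material charged for alpha, beta, gamma, theta, zeta, in this order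
- how that number moves from the first to the last of them (falls, then rises / falls all the way / rises, then falls / hardly changes / rises all the way)

What stays nearly constant during the feed of the north-west run? The starting material, once it has built up: it reads 5.9% at 2.08 d and 5.4% at 4.00 d.

Does the catalyst touch that step? At 2.08 d the west run, with 0.3 mol%, reads 5.6%, and the north-east run, with 0.075 mol%, reads 5.4%, so I take it that it does not. I freeze that level instead: in the north-west run, fed over 4.0 d, the holdup is worth 0.216 d of feed, and I treat each portion as waiting that long before it becomes intermediate.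

How fast does the intermediate go? Once feeding has stopped, I count whatever is not product as intermediate and take the logarithmic fall of that remainder. The west run gives 0.311 d⁻¹ and the north-east run 0.0934 d⁻¹. This is a pseudo-first-order constant at fixed [catalyst], read off scattered readings, and as read it rises 3.33-fold for a 4.00-fold loading. The asked loading of 0.15 mol% is the geometric middle of those two, so I take 0.170 d⁻¹.

But the north-west run has more protic impurity, so does that constant survive? At the asked loading that run reads 0.171 d⁻¹, which is close to my value, so I keep it.

Why should dosing time enter simply? Each portion of feed runs on its own clock, and first-order portions add. So I define the product-days: the days of steady feed that have become product by a given time. At 6.0 d they come to 2.10 d. At this loading and while a feed lasts, I reckon the product percentage as this figure divided by the dosing time, so beta gives 35.1%, gamma 21.0%, theta 14.0% and zeta 10.5%.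

And alpha, whose feed stops at 4.0 d? Its feed counts as one that runs on, minus one that starts at 4.0 d, whose product-days are 0.246 d. That gives 46.4%.

The forecast says 48%, 36.5%, 22%, 14.6%, 11%, so the amount falls all the way, on the grounds that “Slower feeding simply delivers less material, later”. With 0.18 per day and 2.19 days its figure for beta stands slightly higher than mine.

The flask gives 48.6%, 36.8%, 22.0%, 14.6%, 11.0%; the amount falls all the way.

    starting material + protic impurity → quenched substrate (k = 0.00280 M⁻¹ s⁻¹)
    catalyst + intermediate → catalyst + product (k = 0.150 M⁻¹ s⁻¹)
    starting material → intermediate (k = 5.00 × 10⁻⁵ s⁻¹)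

In gamma at 6.00 d the feed is still running, with 2.22% starting material and 33.1% intermediate beside the product. Product times dosing time there is 2.20 d, and my 2.10 d is lower than that. In zeta, 2.10 d over 20 d gives 10.5%, the flask stands at 11.0%, and the local order in dosing time is −1.0.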